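The 1,2-dioxane ring is opened at C5–C6, the bond between the ring CH2 and the fully substituted peroxyketal carbon. The plan exploits that C6, bonded to O1 of the ring and to OMe, is a masked carboxyl carbon, so it enters as an orthoester. In one operation an enantiopure allylic hydroperoxide exchanges onto the side-chain orthoester (O1–C6). The acyclic peroxy orthoester then ionises, and the (Z)-vinylsilane carbon C5 attacks the methoxy(peroxy)carbenium ion. This closes the six-membered peroxide ring and sets C6 under anomeric control from C3. C3 stems from an organocatalytic enal peroxidation. Diimide then saturates C4=C5, and a Sonogashira coupling completes the dienyne chain.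

Key step: step 8

Remark on numbering: ring atoms are O1, O2, C3 (bears CH2CO2Me), C4, C5, C6 (peroxyketal carbon). The same labels are kept for these atoms in all precursors.
Assumption: the facial sense of the amine-catalysed peroxidation follows the usual steric-shielding model of the E-iminium ion, and both catalyst enantiomers are commercial.

Step 1
Reactants: 1 3-(trimethylsilyl)prop-2-ynal; 2 (triphenylphosphoranylidene)acetaldehyde
Product: 3 (E)-5-(trimethylsilyl)pent-2-en-4-ynal
Conditions: CH2Cl2, 0 °C → rt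
Reagents that add atoms: none
Why: Wittig reaction of the stabilised formyl ylide with the very electrophilic ynal should stop after one two-carbon homologation and give the E-enal.

Step 2
Reactants: 3 (E)-5-(trimethylsilyl)pent-2-en-4-ynal
Product: 4 (2E,4Z)-5-(trimethylsilyl)penta-2,4-dienal
Conditions: H2 (1 atm, 1 equiv uptake), Pd/CaCO3 poisoned with Pb(OAc)2, quinoline, EtOAc–hexane, 0 °C
Reagents that add atoms: none
Why: Lindlar semihydrogenation adds H2 syn to the alkyne only, so silicon and C3 end up cis (4Z) while the enal double bond and the aldehyde are left alone.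

Step 3
Reactants: 5 2,3-dimethylbut-2-ene
Product: 7 2-methoxypropan-2-yl hydroperoxide, via acetone O-oxide 6 (not isolated)
Conditions: O3, CH2Cl2–MeOH, −78 °C
Reagents that add atoms: ozone [O-][O+]=O; methanol CO
Why: Ozonolysis of the tetrasubstituted alkene in methanol gives acetone plus carbonyl oxide 6, which the solvent traps as the α-methoxy hydroperoxide.

Step 4
Reactants: 4 (2E,4Z)-5-(trimethylsilyl)penta-2,4-dienal; 7 2-methoxypropan-2-yl hydroperoxide
Product: 8 (R,Z)-3-[(2-methoxypropan-2-yl)peroxy]-5-(trimethylsilyl)pent-4-enal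
Conditions: (R)-2-[diphenyl(trimethylsilyloxy)methyl]pyrrolidine (20 mol %), PhCO2H (20 mol %), toluene, 0 °C
Reagents that add atoms: none
Why: In this iminium-catalysed enantioselective conjugate peroxidation of an enal, the CPh2(OSiMe3) group shields one face of the E-iminium ion so that 7 adds to C3 from the open face to set (R), and silicon on C5 disfavours 1,6-addition both sterically and electronically.

Step 5
Reactants: 8 (R,Z)-3-[(2-methoxypropan-2-yl)peroxy]-5-(trimethylsilyl)pent-4-enal
Product: 9 (R,Z)-3-[(2-methoxypropan-2-yl)peroxy]-5-(trimethylsilyl)pent-4-enoic acid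
Conditions: NaClO2, NaH2PO4, 2-methylbut-2-ene, t-BuOH–H2O, 0 °C
Reagents that add atoms: sodium chlorite [Na+].[O-]Cl=O
Why: Pinnick oxidation is selective for the aldehyde, and its buffered non-basic medium avoids β-elimination of the peroxide and leaves the vinylsilane, the O–O bond and C3 untouched.

Step 6
Reactants: 9 (R,Z)-3-[(2-methoxypropan-2-yl)peroxy]-5-(trimethylsilyl)pent-4-enoic acid
Product: 11 methyl (R,Z)-3-hydroperoxy-5-(trimethylsilyl)pent-4-enoate, via perketal methyl ester 10 (not isolated)
Conditions: TMSCHN2 (1.1 equiv), toluene–MeOH, 0 °C; then PPTS (10 mol %), MeOH, rt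
Reagents that add atoms: (trimethylsilyl)diazomethane C[Si](C)(C)C=[N+]=[N-]
Why: Esterification with the diazomethane equivalent needs no base, and the following acid-catalysed transketalisation to methanol removes the 2-methoxyprop-2-yl group from the peroxide without touching the vinylsilane or C3.

Step 7
Reactants: 12 (triisopropylsilyl)acetylene; 13 trimethyl 4-bromoorthobutyrate (4-bromo-1,1,1-trimethoxybutane)
Product: 15 triisopropyl(6,6,6-trimethoxyhex-1-yn-1-yl)silane, via lithium acetylide 14 (not isolated)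
Conditions: n-BuLi, THF, −78 °C; then 13, DMPU, −78 °C → rt
Reagents that add atoms: none
Why: This is an SN2 alkylation of a lithium acetylide with a primary bromide in a dipolar cosolvent, to which the orthoester is inert.

Step 8
Reactants: 11 methyl (R,Z)-3-hydroperoxy-5-(trimethylsilyl)pent-4-enoate; 15 triisopropyl(6,6,6-trimethoxyhex-1-yn-1-yl)silane
Product: 18 methyl 2-{(3R,6R)-6-methoxy-6-[5-(triisopropylsilyl)pent-4-yn-1-yl]-3,6-dihydro-1,2-dioxin-3-yl}acetate, via peroxy orthoester 16 (not isolated), via methoxy(peroxy)carbenium triflate 17 (not isolated)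
Conditions: 15 (1.2 equiv), PPTS (5 mol %), 4 Å MS, CH2Cl2, 0 °C; then TMSOTf (30 mol %), −78 → −40 °C; Et3N quench
Reagents that add atoms: none
Why: Proposed new method: mild acid exchanges one methoxy group of 15 for the OOH group of 11 to give peroxy orthoester 16, TMSOTf then ionises a second methoxy group, and the methoxy(peroxy)carbenium ion 17 is attacked at C6 by the silicon-bearing carbon C5 of the (Z)-vinylsilane, after which loss of the silyl group restores the C4=C5 double bond and regenerates TMSOTf. The closest known reaction types are the Lewis-acid-mediated trapping of peroxycarbenium ions (from monoperoxyketals) by allylsilanes and tethered alkenes and the acetal-initiated, (Z)-vinylsilane-terminated cyclisation to 5,6-dihydro-2H-pyrans; new is a carboxyl-level cation that keeps one methoxy group on C6. The 3,6-dihydro-1,2-dioxine ring closes in the 6-endo-trig mode, enforced by the β-silicon effect because only attack through C5 puts the charge on C4 next to an axial C–Si bond, whereas 5-exo attack through C4 would give an α-silyl cation. C3 is not touched, and the new centre C6 is controlled by C3 through a chair-like transition state with CH2CO2Me and the side chain pseudoequatorial and OMe pseudoaxial (developing anomeric stabilisation); since C6 is a ketal carbon it stays correctable by the acid-catalysed equilibration in step 9. The step needs C–O ionisation and C–C closure to outrun O–O heterolysis (Criegee or Hock type migration from C3) and demethylation of 17 to the perester, which low temperature, the non-nucleophilic triflate counter-ion and the methoxy donor that keeps charge off O1 should secure. The TIPS-alkyne stays a spectator because its ipso attack on C6 would require an endocyclic vinyl cation.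

Step 9
Reactants: 18 methyl 2-{(3R,6R)-6-methoxy-6-[5-(triisopropylsilyl)pent-4-yn-1-yl]-3,6-dihydro-1,2-dioxin-3-yl}acetate
Product: 19 methyl 2-{(3S,6R)-6-methoxy-6-[5-(triisopropylsilyl)pent-4-yn-1-yl]-1,2-dioxan-3-yl}acetate
Conditions: KO2CN=NCO2K (excess), AcOH, MeOH–CH2Cl2, 0 °C → rt; then PPTS (10 mol %), MeOH, rt
Reagents that add atoms: none
Why: Diimide reduction delivers H2 concertedly to the cis ring alkene without cleaving the O–O bond and ahead of the alkyne shielded by the triisopropylsilyl group, and the closing acid-catalysed ketal equilibration in methanol funnels any C6 epimer into the chair with axial OMe (anomeric effect) and both carbon substituents equatorial, which is the (3S,6R) isomer.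

Step 10
Reactants: 19 methyl 2-{(3S,6R)-6-methoxy-6-[5-(triisopropylsilyl)pent-4-yn-1-yl]-1,2-dioxan-3-yl}acetate
Product: 20 methyl 2-[(3S,6R)-6-methoxy-6-(pent-4-yn-1-yl)-1,2-dioxan-3-yl]acetate
Conditions: TBAF (1.2 equiv), AcOH (1.2 equiv), THF, 0 °C → rt
Reagents that add atoms: none
Why: This is a fluoride-induced protodesilylation of the alkynylsilane, and buffering with acetic acid suppresses retro-oxa-Michael opening at the β-peroxy ester, so C3 is not scrambled.

Step 11
Reactants: 21 9-bromonon-1-ene
Product: 22 undec-1-en-10-yne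
Conditions: LiC≡CH·H2NCH2CH2NH2, DMSO, rt
Reagents that add atoms: lithium acetylide–ethylenediamine complex [Li]C#C.NCCN
Why: SN2 alkylation of lithium acetylide by an unhindered primary bromide is a standard two-carbon extension.

Step 12
Reactants: 22 undec-1-en-10-yne
Product: 24 (E)-1-iodoundeca-1,10-diene, via alkenylzirconocene chloride 23 (not isolated)
Conditions: Cp2Zr(H)Cl (1.0 equiv), CH2Cl2, 0 °C → rt; then I2, 0 °C
Reagents that add atoms: iodine II
Why: Hydrozirconation is syn, places zirconium on the terminal alkyne carbon and is faster for the alkyne than for the terminal alkene, and iodinolysis with retention gives the E-vinyl iodide.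

Step 13
Reactants: 20 methyl 2-[(3S,6R)-6-methoxy-6-(pent-4-yn-1-yl)-1,2-dioxan-3-yl]acetate; 24 (E)-1-iodoundeca-1,10-diene
Product: 25 methyl 2-{(3S,6R)-6-[(6E)-hexadeca-6,15-dien-4-yn-1-yl]-6-methoxy-1,2-dioxan-3-yl}acetate
Conditions: Pd(PPh3)4 (5 mol %), CuI (10 mol %), i-Pr2NH, THF, rt
Reagents that add atoms: none
Why: Sonogashira coupling forms the sp–sp2 bond with retention of the E geometry under mild amine conditions that a dialkyl peroxide and the β-peroxy ester should tolerate.

Compound list
1 | 3-(trimethylsilyl)prop-2-ynal | C[Si](C)(C)C#CC=O | starting material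
2 | (triphenylphosphoranylidene)acetaldehyde | O=CC=P(c1ccccc1)(c1ccccc1)c1ccccc1 | starting material
3 | (E)-5-(trimethylsilyl)pent-2-en-4-ynal | C[Si](C)(C)C#C/C=C/C=O | intermediate
4 | (2E,4Z)-5-(trimethylsilyl)penta-2,4-dienal | O=C/C=C/C=C\[Si](C)(C)C | intermediate
5 | 2,3-dimethylbut-2-ene | CC(C)=C(C)C | starting material
6 | acetone O-oxide (not isolated) | CC(C)=[O+][O-] | intermediate
7 | 2-methoxypropan-2-yl hydroperoxide | COC(C)(C)OO | intermediate
8 | (R,Z)-3-[(2-methoxypropan-2-yl)peroxy]-5-(trimethylsilyl)pent-4-enal | O=CC[C@@H](OOC(C)(C)OC)/C=C\[Si](C)(C)C | intermediate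
9 | (R,Z)-3-[(2-methoxypropan-2-yl)peroxy]-5-(trimethylsilyl)pent-4-enoic acid | OC(=O)C[C@@H](OOC(C)(C)OC)/C=C\[Si](C)(C)C | intermediate
10 | methyl (R,Z)-3-[(2-methoxypropan-2-yl)peroxy]-5-(trimethylsilyl)pent-4-enoate (not isolated) | COC(=O)C[C@@H](OOC(C)(C)OC)/C=C\[Si](C)(C)C | intermediate
11 | methyl (R,Z)-3-hydroperoxy-5-(trimethylsilyl)pent-4-enoate | COC(=O)C[C@@H](OO)/C=C\[Si](C)(C)C | intermediate
12 | (triisopropylsilyl)acetylene | C#C[Si](C(C)C)(C(C)C)C(C)C | starting material
13 | trimethyl 4-bromoorthobutyrate (4-bromo-1,1,1-trimethoxybutane) | COC(OC)(OC)CCCBr | starting material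
14 | lithium (triisopropylsilyl)acetylide (not isolated) | [Li]C#C[Si](C(C)C)(C(C)C)C(C)C | intermediate
15 | triisopropyl(6,6,6-trimethoxyhex-1-yn-1-yl)silane | COC(CCCC#C[Si](C(C)C)(C(C)C)C(C)C)(OC)OC | intermediate
16 | methyl (R,Z)-3-{[1,1-dimethoxy-6-(triisopropylsilyl)hex-5-yn-1-yl]peroxy}-5-(trimethylsilyl)pent-4-enoate (not isolated) | COC(=O)C[C@@H](OOC(OC)(OC)CCCC#C[Si](C(C)C)(C(C)C)C(C)C)/C=C\[Si](C)(C)C | intermediate
17 | methoxy(peroxy)carbenium triflate derived from 16 by loss of methoxide (not isolated) | COC(=O)C[C@@H](OO[C+](OC)CCCC#C[Si](C(C)C)(C(C)C)C(C)C)/C=C\[Si](C)(C)C.[O-]S(=O)(=O)C(F)(F)F | intermediate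
18 | methyl 2-{(3R,6R)-6-methoxy-6-[5-(triisopropylsilyl)pent-4-yn-1-yl]-3,6-dihydro-1,2-dioxin-3-yl}acetate | CC(C)[Si](C#CCCC[C@]1(OC)C=C[C@@H](CC(=O)OC)OO1)(C(C)C)C(C)C | intermediate
19 | methyl 2-{(3S,6R)-6-methoxy-6-[5-(triisopropylsilyl)pent-4-yn-1-yl]-1,2-dioxan-3-yl}acetate | CC(C)[Si](C#CCCC[C@]1(OC)CC[C@@H](CC(=O)OC)OO1)(C(C)C)C(C)C | intermediate
20 | methyl 2-[(3S,6R)-6-methoxy-6-(pent-4-yn-1-yl)-1,2-dioxan-3-yl]acetate | C#CCCC[C@]1(OC)CC[C@@H](CC(=O)OC)OO1 | intermediate
21 | 9-bromonon-1-ene | C=CCCCCCCCBr | starting material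
22 | undec-1-en-10-yne | C=CCCCCCCCC#C | intermediate
23 | chloro[(E)-undeca-1,10-dien-1-yl]zirconocene (not isolated) | C=CCCCCCCC/C=C/[Zr](Cl)(C1C=CC=C1)C1C=CC=C1 | intermediate
24 | (E)-1-iodoundeca-1,10-diene | C=CCCCCCCC/C=C/I | intermediate
25 | methyl 2-{(3S,6R)-6-[(6E)-hexadeca-6,15-dien-4-yn-1-yl]-6-methoxy-1,2-dioxan-3-yl}acetate | C=CCCCCCCC/C=C/C#CCCC[C@]1(OC)CC[C@@H](CC(=O)OC)OO1 | target

Total step count: 13. Longest linear sequence: 9 steps (1, 2, 4, 5, 6, 8, 9, 10, 13).

Steps most likely to fail

1) Step 8 (Proposed new method).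
- What may go wrong: the activated peroxide may undergo O–O heterolysis with migration of the alkenyl group or hydrogen from C3. The cation may be demethylated to the perester. The vinylsilane may be protodesilylated before the C–C bond forms.
- Fallback: it uses known chemistry and closes the ring through O1–C6 instead. It sets out from 15 and 7 and comes back at 19.
- Addition of but-3-enylmagnesium bromide to orthoester 15 (Et2O–toluene, reflux) gives (6,6-dimethoxydec-9-en-1-yn-1-yl)triisopropylsilane F1, which aqueous HCl work-up hydrolyses to 10-(triisopropylsilyl)dec-1-en-9-yn-5-one F2.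
- Cross-metathesis with crotonaldehyde (second-generation Hoveyda–Grubbs catalyst, CH2Cl2, 40 °C) gives (E)-6-oxo-11-(triisopropylsilyl)undec-2-en-10-ynal F3.
- Peroxidation with 7 under the conditions of step 4 gives (S)-3-[(2-methoxypropan-2-yl)peroxy]-6-oxo-11-(triisopropylsilyl)undec-10-ynal F4.
- Pinnick oxidation gives (S)-3-[(2-methoxypropan-2-yl)peroxy]-6-oxo-11-(triisopropylsilyl)undec-10-ynoic acid F5, and TMSCHN2 gives methyl (S)-3-[(2-methoxypropan-2-yl)peroxy]-6-oxo-11-(triisopropylsilyl)undec-10-ynoate F6.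
- PPTS in MeOH then cleaves the perketal, the freed OOH group adds to the C6 ketone, and methyl ketal formation under anomeric control leads to 19. Steps 8 and 9 are bypassed.

2) Step 4.
- What may go wrong: the 4Z geometry may erode by rotation in the extended iminium ion. The hydroperoxide may add in the 1,6 sense. The enamine may collapse onto the O–O bond to give the epoxide.
- Fallback: the stereocentre is set before the Z-alkene exists. It sets out from 3 and comes back at 10.
- Enynal 3 is peroxidised with 7 under the conditions of step 4 to (R)-3-[(2-methoxypropan-2-yl)peroxy]-5-(trimethylsilyl)pent-4-ynal F7.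
- Pinnick oxidation gives (R)-3-[(2-methoxypropan-2-yl)peroxy]-5-(trimethylsilyl)pent-4-ynoic acid F8, and TMSCHN2 gives methyl (R)-3-[(2-methoxypropan-2-yl)peroxy]-5-(trimethylsilyl)pent-4-ynoate F9.
- Syn-hydroboration with dicyclohexylborane (THF, 0 °C, boron to the silicon-bearing carbon) gives methyl (R,Z)-5-(dicyclohexylboranyl)-3-[(2-methoxypropan-2-yl)peroxy]-5-(trimethylsilyl)pent-4-enoate F10. Protonolysis with AcOH proceeds with retention and gives 10.

3) Step 9.
- What may go wrong: the hindered ring alkene next to the quaternary C6 may reduce slowly, so that a large excess of diimide also begins to reduce the silylalkyne.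
- Fallback: the ring is saturated before any other multiple bond is present. It sets out from 11, 13 and 24 and comes back at 25.
- Hydroperoxide 11 is combined with the commercial bromo orthoester 13 itself under the conditions of step 8 to give methyl 2-[(3R,6R)-6-(3-bromopropyl)-6-methoxy-3,6-dihydro-1,2-dioxin-3-yl]acetate F11.
- Diimide followed by PPTS/MeOH, as in step 9, gives methyl 2-[(3S,6S)-6-(3-bromopropyl)-6-methoxy-1,2-dioxan-3-yl]acetate F12. It has the same spatial arrangement as 19, and the C6 descriptor changes only because of bromine.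
- Separately, Sonogashira coupling of 24 with (trimethylsilyl)acetylene gives (E)-trimethyl(trideca-3,12-dien-1-yn-1-yl)silane F13, and K2CO3 in MeOH gives (E)-trideca-3,12-dien-1-yne F14.
- An alkyl Sonogashira coupling of F12 with F14 ([(C3H5)PdCl]2, 1,3-bis(1-adamantyl)imidazolium chloride, CuI, Cs2CO3, DMF–Et2O, 45–60 °C) gives 25.

Further compounds
F1 | step 8 | (6,6-dimethoxydec-9-en-1-yn-1-yl)triisopropylsilane | C=CCCC(OC)(OC)CCCC#C[Si](C(C)C)(C(C)C)C(C)C
F2 | step 8 | 10-(triisopropylsilyl)dec-1-en-9-yn-5-one | C=CCCC(=O)CCCC#C[Si](C(C)C)(C(C)C)C(C)C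
F3 | step 8 | (E)-6-oxo-11-(triisopropylsilyl)undec-2-en-10-ynal | O=C/C=C/CCC(=O)CCCC#C[Si](C(C)C)(C(C)C)C(C)C
F4 | step 8 | (S)-3-[(2-methoxypropan-2-yl)peroxy]-6-oxo-11-(triisopropylsilyl)undec-10-ynal | O=CC[C@@H](OOC(C)(C)OC)CCC(=O)CCCC#C[Si](C(C)C)(C(C)C)C(C)C
F5 | step 8 | (S)-3-[(2-methoxypropan-2-yl)peroxy]-6-oxo-11-(triisopropylsilyl)undec-10-ynoic acid | OC(=O)C[C@@H](OOC(C)(C)OC)CCC(=O)CCCC#C[Si](C(C)C)(C(C)C)C(C)C
F6 | step 8 | methyl (S)-3-[(2-methoxypropan-2-yl)peroxy]-6-oxo-11-(triisopropylsilyl)undec-10-ynoate | COC(=O)C[C@@H](OOC(C)(C)OC)CCC(=O)CCCC#C[Si](C(C)C)(C(C)C)C(C)C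
F7 | step 4 | (R)-3-[(2-methoxypropan-2-yl)peroxy]-5-(trimethylsilyl)pent-4-ynal | O=CC[C@@H](OOC(C)(C)OC)C#C[Si](C)(C)C
F8 | step 4 | (R)-3-[(2-methoxypropan-2-yl)peroxy]-5-(trimethylsilyl)pent-4-ynoic acid | OC(=O)C[C@@H](OOC(C)(C)OC)C#C[Si](C)(C)C
F9 | step 4 | methyl (R)-3-[(2-methoxypropan-2-yl)peroxy]-5-(trimethylsilyl)pent-4-ynoate | COC(=O)C[C@@H](OOC(C)(C)OC)C#C[Si](C)(C)C
F10 | step 4 | methyl (R,Z)-5-(dicyclohexylboranyl)-3-[(2-methoxypropan-2-yl)peroxy]-5-(trimethylsilyl)pent-4-enoate | COC(=O)C[C@@H](OOC(C)(C)OC)/C=C(\[Si](C)(C)C)B(C1CCCCC1)C1CCCCC1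
F11 | step 9 | methyl 2-[(3R,6R)-6-(3-bromopropyl)-6-methoxy-3,6-dihydro-1,2-dioxin-3-yl]acetate | BrCCC[C@]1(OC)C=C[C@@H](CC(=O)OC)OO1
F12 | step 9 | methyl 2-[(3S,6S)-6-(3-bromopropyl)-6-methoxy-1,2-dioxan-3-yl]acetate | BrCCC[C@]1(OC)CC[C@@H](CC(=O)OC)OO1
F13 | step 9 | (E)-trimethyl(trideca-3,12-dien-1-yn-1-yl)silane | C=CCCCCCCC/C=C/C#C[Si](C)(C)C
F14 | step 9 | (E)-trideca-3,12-dien-1-yne | C=CCCCCCCC/C=C/C#C
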